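## Structural features

The target is a 6,7-seco-ent-kauranoid of the spiro-lactone class (atom labels follow ent-kaurane numbering). Ring A is a 4,4-dimethylcyclohex-2-enone (C1 ketone, C2=C3) whose C10 is the spiro atom of a δ-lactone (C10–C20–O–C7(=O)–C8–C9). The lactone is cis-fused through C8–C9 to cyclohexane ring C (C8, C9, C11–C14), and the bridge C15–C16 from C8 to C13 closes ring D, so rings C and D form a bicyclo[3.2.1]octane. Four stereocentres are contiguous (C5–C10–C9–C8), two of them quaternary (C10, C8) with the methine C9 between them; C13 (bridgehead tertiary carbinol) and C15 (allylic carbinol, hydroxyl syn to the C9–C11–C12 bridge and anti to O13) complete the set. On ring A the formyl carbon C6 is cis to C20 and trans to C9. Fragile elements are the aldehyde with its epimerisable α-centre C5, the acid-labile 15-ol beside the exocyclic C16=C17 alkene, two enones of similar hydride affinity, the β-acyl lactone centre C8 (retro-Claisen) and the C13–C16–C15 β-hydroxy ketone array (retro-aldol) in the intermediates. The real difficulty is the congested C8–C9–C10 triad combined with the 1,3-relation between the C13 oxygen and C8. The key step exploits the fact that C8–C9 is the α,β-bond of the lactone carbonyl C7: with an acetyl group (C15, C16) on C8 it is a doubly activated dienophile, and a diene with sulfur on C12 and oxygen on C13 closes ring C with the oxygen where ring D needs it.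

## Logic of the disconnections

34 ⇒ 33. No skeletal bond is cut; the C6 aldehyde is masked as its dimethyl acetal. The aldehyde (epimerisable C5, hydride-sensitive) is the least durable group and is released last. The forward step must be an acid treatment mild enough for the allylic 15-ol.

33 ⇒ 32. The C15 carbinol is traced to the ketone that serves both the aldol and the methylenation. The forward step needs exo-face hydride delivery and discrimination from the ring A enone; both are asked of the neighbouring C13 hydroxyl.

32 ⇒ 30 ⇒ 29. The ring A enone is traced to a C1 silyl ether. C1 stays at the alcohol level through all base steps, which excludes C2 enolisation and translactonisation. The forward step needs an oxidation/dehydrogenation that can use only C2–C3.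

29 ⇒ 26. The C16=C17 bond is cut. The exocyclic enone is a Michael acceptor and is added only after ring D exists. Enolisation is possible only toward C16 because C8 is quaternary.

26 ⇒ 25. The C13–C16 bond is cut (aldol). The tetracycle becomes a cis-fused bicyclic lactone carrying a methyl ketone on C8 and a ketone at C13. The forward step needs the acetyl group axial on ring C and a base that does not cleave the acyl lactone.

25 ⇒ 24 ⇒ 23. The C13 ketone is traced to an enol acetate flanked by a C12 sulfide, the regiochemical control element of the cycloaddition. The forward steps need a non-basic enol ester cleavage and a reductive C–S scission that leave the β-keto lactone intact.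

23 ⇒ 16 + 22. The C8–C14 and C9–C11 bonds are cut. This removes ring C and both stereocentres C8 and C9 in one convergent step. The forward step needs sulfur-controlled regiochemistry, attack on the lactone face anti to the C5 arm, and enough reactivity at the neopentyl carbon C9.

16 ⇒ 14 ⇒ 13 ⇒ 12. The C8=C9 bond (Knoevenagel) and the C7–O ester bond are cut. The lactone reduces to a quaternary C10 bearing two one-carbon arms at different oxidation levels. Acylating O20 first makes the condensation at the neopentyl aldehyde intramolecular and fixes the alkene geometry. The demand is that the C9 and C20 arms never become equivalent.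

12 ⇒ 11 ⇒ 9 ⇒ 8 ⇒ 7. No skeletal bond is cut except the terminal alkene carbon, which is lost on ozonolysis. The ester becomes C20–OH, the hydroxymethyl group becomes the C9 arm, the ketone becomes the protected C1 carbinol and the vinyl group becomes the C6 acetal. The demands are a directed C1 reduction and conditions that exclude silyl or acyl migration between the neighbouring oxygens.

7 ⇒ 6. The C10–C9 bond is cut (aldol with formaldehyde). This removes the quaternary centre; the forward step must bring the electrophile in anti to the C5 vinyl group.

6 ⇒ 5. The C5–C6 bond is cut (conjugate vinylation). This removes the last stereocentre; the forward step must set C5 by catalyst control next to quaternary C4.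

5 ⇒ 2 ⇒ 1. The C10=C5 unsaturation and the C10–C20 bond are cut, leading to a symmetric commercial ketone; regiochemistry is not an issue.

22 ⇒ 21 ⇒ 19 ⇒ 17 + 18. The enol ester O–acyl bond, the C=C bond of the thio-enone and the C–S bond are cut. The diene reduces to two commercial compounds; the enone 21 must be used at once.

## Other disconnections considered

Alternative 1: The cut is at C10–C20 and C5–C6, the two bonds that join ring A to the lactone methylene and to the formyl carbon. In the forward direction, irradiation (350 nm) of enone ester A1 makes the C10=C5 bond add across the tethered 2-acetoxyvinyl ester to give cyclobutane A2; the C20–C6 bond of the four-membered ring must be broken later.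
- In its favour: C5 and the spiro centre C10 are set in one step, the cis relation of C20 and C6 is enforced by the cyclobutane, and the lactone ring closes in the same event. No redox exchange at C10 is needed. On the C5/C10 relation this is equal to or better than the chosen plan in certainty and better in step count.
- Against it: facial control must be relayed from C9 across an ester tether that prefers an extended conformation, and straight versus crossed addition is not secure for a tether that closes a six-membered ring. C20 is not α to a carbonyl, so the scission cannot be a retro-aldol; it would need alkoxy-radical β-scission with hydrogen capture at C20.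
- Comparison: in A2, C8 is still a methylene. Quaternary C8, ring C and ring D would all have to be built afterwards on a hindered lactone α-carbon, so the hardest part of the structure is postponed, whereas the chosen cycloaddition solves it in one step. Mechanistically both are cycloadditions; the photochemical one is stepwise through a triplet biradical and offers less regiochemical control.

Alternative 2: The cut is at C8–C9 by a retro-[3,3] shift. In the forward direction the silyl ketene acetal of alkenyl δ-lactone A3 (LDA, Me3SiCl) rearranges, forming C8–C9, breaking O–C12 and contracting the lactone to cyclohexene acid A4.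
- In its favour: C8 and C9 are set together through a boat transition state imposed by the ring, which is equal to the cycloaddition in certainty for the C8/C9 relation. The sense relative to C10 comes from a pre-set carbinol centre (C12) and not from π-facial bias of the spiro centre, which is better in principle. The C13 oxygen is in place without a sulfur auxiliary, which is better (no desulfurisation). The propargyl arm on C8 prepares ring D.
- Against it: C12 must first be set in the right sense relative to the remote C10, which needs reagent control and extra steps. The new bond still forms at a carbon next to quaternary C10. The C1 ketone of A3 is enolisable under LDA. A separately made α-propargyl lactone must be joined to ring A, and the acid must later be lactonised onto C20.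
- Comparison: the route is longer and linear where the chosen plan joins two fragments and forms two bonds in one step; both key steps are pericyclic.

Alternative 3: The cut is at C13–C16. In the forward direction SmI2 (HMPA, t-BuOH) converts the C13 ketone of keto alkyne A5 into a ketyl that adds to the alkyne carbon C16, closing ring D as tetracycle A6 with the bridgehead carbinol and the C16=C17 methylene.
- In its favour: the closure is irreversible and delivers the carbinol and the exocyclic alkene in one step. That is better than the aldol–methylenation pair of the chosen plan in step economy and in thermodynamic security. The C15 oxygen is already present.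
- Against it: the C15 stereocentre and the propargylic unit must be installed on quaternary C8 beforehand, whereas the acetyl group of the chosen dienophile comes with the Knoevenagel step. A5 as formulated has a second ketone at C1 that would also be reduced, so C1 would have to be carried as a protected carbinol.
- Comparison: this is an endgame move only. It does not address ring C or the C8–C9–C10 triad and would have to be combined with Alternative 2 or a modified dienophile. In the skeleton reached it is equal to the chosen ring D closure.

Key step: step 15

Remark: the facial sense of the rhodium-catalysed vinyl transfer in step 3 is assigned by analogy with cyclohex-2-enone, where (R)-BINAP delivers the new group to the face needed here; (S)-BINAP is to be used if the 2-ester reverses it.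

## Route

Step 1
Reactants: 1 4,4-dimethylcyclohexanone
Product: 2 methyl 5,5-dimethyl-2-oxocyclohexane-1-carboxylate
Conditions: NaH, (MeO)2CO, THF, reflux; aq. HCl work-up
Reagents that add atoms: dimethyl carbonate, COC(=O)OC
Why: Claisen-type C-acylation of the ketone enolate; the ketone is symmetric, so one regioisomer forms, and deprotonation of the β-keto ester product drives the reaction.

Step 2
Reactants: 2 methyl 5,5-dimethyl-2-oxocyclohexane-1-carboxylate
Product: 5 methyl 3,3-dimethyl-6-oxocyclohex-1-ene-1-carboxylate (enone ester; C10=C5), via α-phenylselanyl keto ester 3 (not isolated), via selenoxide 4 (not isolated)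
Conditions: PhSeCl, pyridine, CH2Cl2, 0 °C; then 30% H2O2, 0 °C → rt
Reagents that add atoms: none
Why: α-Selenenylation of the β-keto ester and selenoxide syn-elimination; the only β-hydrogens are on the CH2 next to the gem-dimethyl carbon, so the C10=C5 enone forms and quaternary C4 blocks aromatisation.

Step 3
Reactants: 5 methyl 3,3-dimethyl-6-oxocyclohex-1-ene-1-carboxylate
Product: 6 methyl (6S)-6-ethenyl-5,5-dimethyl-2-oxocyclohexane-1-carboxylate (C5 vinyl; C10 stereolabile, partly enolised)
Conditions: CH2=CHBF3K, [Rh(cod)2]BF4 (cat.), (R)-BINAP, Et3N, toluene/H2O, 60 °C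
Reagents that add atoms: potassium vinyltrifluoroborate, C=C[B-](F)(F)F.[K+]
Why: Hayashi–Miyaura-type rhodium-catalysed 1,4-addition of an alkenylboron reagent to an activated cyclic enone; the BINAP–rhodium alkenyl complex differentiates the enone faces and sets C5, while C10 remains a labile β-keto ester centre that is fixed in step 4.

Step 4
Reactants: 6 methyl (6S)-6-ethenyl-5,5-dimethyl-2-oxocyclohexane-1-carboxylate
Product: 7 methyl (1S,6R)-6-ethenyl-1-(hydroxymethyl)-5,5-dimethyl-2-oxocyclohexane-1-carboxylate (hydroxymethyl = C9 arm, trans to the C5 vinyl group; ester = future C20, cis to it)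
Conditions: 37% aq. HCHO, KHCO3, THF, 0 °C → rt
Reagents that add atoms: formaldehyde, C=O
Why: Aldol addition of the β-keto ester enolate to formaldehyde under weak base; the electrophile should enter anti to the adjacent C5 vinyl group, which fixes quaternary C10 with the C9 arm trans to C6.

Step 5
Reactants: 7 methyl (1S,6R)-6-ethenyl-1-(hydroxymethyl)-5,5-dimethyl-2-oxocyclohexane-1-carboxylate
Product: 8 methyl (1S,2S,6R)-6-ethenyl-2-hydroxy-1-(hydroxymethyl)-5,5-dimethylcyclohexane-1-carboxylate (C1 hydroxyl trans to the C9 arm, cis to the ester)
Conditions: Me4NBH(OAc)3, MeCN/AcOH, −30 → 0 °C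
Reagents that add atoms: none
Why: Evans–Saksena hydroxyl-directed reduction: the C9 hydroxyl binds boron and hydride reaches C1 from the face of the C9 arm, so the C1 hydroxyl ends trans to C9; the ester and alkene are inert and the acidic medium avoids retro-aldol loss of formaldehyde.

Step 6
Reactants: 8 diol ester
Product: 9 bis(tert-butyldimethylsilyl) ether of 8 (silyl ethers on O1 and O9; ester and vinyl unchanged)
Conditions: TBSOTf, 2,6-lutidine, CH2Cl2, 0 °C → rt
Reagents that add atoms: tert-butyldimethylsilyl triflate, CC(C)(C)[Si](C)(C)OS(=O)(=O)C(F)(F)F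
Why: Silylation of both hydroxyls with the silyl triflate, which is reactive enough for the hindered C1 carbinol; it precedes acetal formation because silyl triflates attack dimethyl acetals.

Step 7
Reactants: 9 bis-silyl ether
Product: 11 C6 dimethyl acetal (ring A with O1-TBS, C9H2-OTBS, C20 methyl ester, C5 dimethoxymethyl group), via C6 aldehyde 10 (not isolated)
Conditions: O3, CH2Cl2/MeOH, −78 °C; Me2S; then HC(OMe)3, PPTS, MeOH, rt
Reagents that add atoms: methanol, CO; trimethyl orthoformate, COC(OC)OC
Why: Ozonolysis of the only alkene with reductive work-up gives the C6 aldehyde, which is acetalised at once so that C5, α to it, is not exposed; mild PPTS catalysis is chosen so that the neopentyl primary silyl ether survives.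

Step 8
Reactants: 11 C6 dimethyl acetal ester
Product: 12 C20 primary alcohol (C10 bearing CH2OH cis to the acetal arm and CH2OTBS trans to it)
Conditions: i-Bu2AlH, CH2Cl2, −78 → 0 °C
Reagents that add atoms: none
Why: Hydride reduction of the hindered methyl ester to the primary alcohol; the covalent aluminium alkoxide and low temperature should prevent migration of either silyl group to the new hydroxyl.

Step 9
Reactants: 12 C20 primary alcohol
Product: 13 C20 acetoacetate ester
Conditions: 2,2,6-trimethyl-4H-1,3-dioxin-4-one, toluene, 110 °C
Reagents that add atoms: 2,2,6-trimethyl-4H-1,3-dioxin-4-one, CC1=CC(=O)OC(C)(C)O1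
Why: Thermal retro-[4+2] of the dioxinone releases acetylketene, which acylates the C20 hydroxyl under neutral conditions (no base, hence no silyl migration) and installs C7, C8, C15 and C16.

Step 10
Reactants: 13 C20 acetoacetate ester
Product: 14 C9 primary alcohol (O1-TBS and acetoacetate retained)
Conditions: HF·pyridine, pyridine, THF, 0 °C
Reagents that add atoms: none
Why: Buffered fluoride cleaves the primary silyl ether much faster than the secondary one flanked by quaternary C10; short, non-basic conditions are used so that the acetoacetyl group does not migrate from O20 to O9.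

Step 11
Reactants: 14 C9 primary alcohol
Product: 16 spiro 3-acetyl-5,6-dihydro-2H-pyran-2-one (pyranone C5 = C10 of ring A; ring A with C1 OTBS trans to C9, gem-dimethyl C4, C5 dimethoxymethyl cis to C20), via C9 aldehyde 15 (not isolated)
Conditions: Dess–Martin periodinane, NaHCO3, CH2Cl2, 0 °C → rt; then ethylenediammonium diacetate (cat.), CH2Cl2, rt
Reagents that add atoms: none
Why: Dess–Martin oxidation gives the C9 aldehyde, held six atoms from the active methylene, and ammonium carboxylate catalysis should close the lactone ring by intramolecular Knoevenagel condensation; the tether fixes the alkene geometry and overcomes the low reactivity of a neopentyl aldehyde.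

Step 12
Reactants: 17 3-chlorobutan-2-one; 18 thiophenol
Product: 19 3-(phenylthio)butan-2-one
Conditions: K2CO3, acetone, rt
Reagents that add atoms: none
Why: SN2 displacement of the α-chloro ketone by thiolate, a fast reaction for α-halo ketones.

Step 13
Reactants: 19 3-(phenylthio)butan-2-one
Product: 21 3-(phenylthio)but-3-en-2-one, via 3-chloro-3-(phenylthio)butan-2-one 20 (not isolated)
Conditions: N-chlorosuccinimide, CH2Cl2, 0 °C → rt; then i-Pr2NEt, 0 °C
Reagents that add atoms: none
Why: α-Chlorination of the sulfide at the carbon between sulfur and carbonyl (through the chlorosulfonium salt) and dehydrochlorination toward the only β-hydrogens give the 2-thio enone; it is used at once because it dimerises on standing.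

Step 14
Reactants: 21 3-(phenylthio)but-3-en-2-one
Product: 22 2-acetoxy-3-(phenylthio)buta-1,3-diene
Conditions: KN(SiMe3)2, THF, −78 °C; then Ac2O
Reagents that add atoms: acetic anhydride, CC(=O)OC(C)=O
Why: Kinetic deprotonation of the methyl ketone by a hindered amide base and O-acylation of the cross-conjugated potassium enolate give the dienyl acetate; inverse addition at low temperature suppresses Michael self-condensation.

Step 15
Reactants: 16 spiro 3-acetyl-5,6-dihydro-2H-pyran-2-one; 22 2-acetoxy-3-(phenylthio)buta-1,3-diene
Product: 23 cycloadduct: lactone cis-fused to a cyclohexene ring C bearing the C8 acetyl group, the C13 enol acetate and the C12 phenylthio group (H9 syn to the acetyl group; C11 on the lactone face anti to C5)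
Conditions: 22 (3 equiv), ZnCl2 (1 equiv), CH2Cl2/Et2O, −20 °C → rt
Reagents that add atoms: none
Why: Concerted, asynchronous normal-demand [4+2] cycloaddition in which ZnCl2 is held as a chelate between the lactone and acetyl oxygens of 16, lowering the LUMO and keeping the Lewis acid away from the acetal. The closest known reaction types are the sulfur-directed cycloadditions of 2-acyloxy-3-(arylthio)butadienes and the ZnCl2-promoted additions of dienes to 2-acyl and 2-alkoxycarbonyl cycloalkenones that carry a quaternary carbon next to the β-position. Ring C is closed as a cyclohexene by a suprafacial six-electron annulation in which C9–C11 (the more advanced bond) and C8–C14 form on the same face of the lactone alkene. Sulfur is the stronger donor, so the largest HOMO coefficient lies on C11 and pairs with the largest LUMO coefficient at the β-carbon C9; the oxygen therefore ends on C13, 1,3 to C8. C8 and C9 are set relative to each other by suprafacial addition to the ring-constrained cis alkene, which gives the cis-fused lactone with H9 syn to the acetyl group. They are set relative to C10 by attack antiperiplanar to the C10–C5 bond, the larger ring A arm (it bears the acetal and is buttressed by the gem-dimethyl group), that is on the face flanked by C1. No endo/exo question arises because the diene termini are unsubstituted. If some hetero-cycloaddition through the acetyl oxygen occurs, the resulting 2-alkenyl dihydropyran is an allyl vinyl ether that can pass to 23 by [3,3] shift on warming.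

Step 16
Reactants: 23 cycloadduct
Product: 24 C13 ketone with C12 phenylthio group (mixture at C12)
Conditions: NH3, MeOH, 0 °C
Reagents that add atoms: none
Why: Aminolysis of the enol ester, an activated acyl donor, liberates the C13 ketone; ammonia is nucleophilic but barely basic, so the alkyl lactone, the quaternary β-keto lactone (retro-Claisen) and the acetyl group (premature aldol) should be left alone.

Step 17
Reactants: 24 α-phenylthio ketone
Product: 25 diketone (C8 acetyl, C13 ketone; C12 methylene)
Conditions: SmI2, THF/MeOH, −78 °C
Reagents that add atoms: none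
Why: Reductive cleavage of the C–S bond α to the ketone by electron transfer from SmI2 with methanol as proton source; unactivated ketones, the lactone and the acetal do not react at this temperature, and a mercury amalgam is avoided.

Step 18
Reactants: 25 diketone
Product: 26 tetracyclic ketol (ring D closed: C13 bridgehead hydroxyl, C16 methylene, C15 ketone)
Conditions: KOt-Bu (cat.), t-BuOH/THF, 0 °C → rt
Reagents that add atoms: none
Why: Intramolecular aldol addition under equilibrating conditions; only the acetyl methyl enolate can reach a ketone through an unstrained five-membered closure, giving the bicyclo[3.2.1]octane whose C13 configuration is dictated by the bridge. The hindered, non-nucleophilic base is chosen to avoid retro-Claisen cleavage of the acyl lactone.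

Step 19
Reactants: 26 tetracyclic ketol
Product: 29 exocyclic enone (C16=C17 methylene, C15 ketone, C13 hydroxyl, O1-TBS, C6 acetal), via Mannich base 27 (not isolated), via methiodide 28 (not isolated)
Conditions: LiN(SiMe3)2 (2.5 equiv), THF, −78 °C; CH2=NMe2+ I−, −78 → 0 °C; then MeI, CH2Cl2, rt; then DBU, rt
Reagents that add atoms: N,N-dimethylmethyleneiminium iodide, C=[N+](C)C.[I-]
Why: Mannich methylenation: the dilithio alkoxide enolate (enolisation is possible only toward C16, and once the enolate exists retro-aldol is blocked) adds to the iminium salt, and quaternisation followed by E1cB elimination gives the exocyclic enone.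

Step 20
Reactants: 29 exocyclic enone
Product: 30 C1,C13 diol (C1 secondary hydroxyl freed)
Conditions: HF·pyridine, pyridine, THF, 0 °C → rt
Reagents that add atoms: none
Why: Fluoride-mediated cleavage of the remaining silyl ether under buffered conditions that should spare the dimethyl acetal; no base is present that could add to the exocyclic enone.

Step 21
Reactants: 30 C1,C13 diol
Product: 32 ring A enone (C1 ketone, C2=C3) with C15 ketone, C16=C17 and C6 acetal, via C1 ketone 31 (not isolated)
Conditions: IBX, DMSO, rt → 70 °C
Reagents that add atoms: none
Why: IBX oxidises the C1 carbinol to the ketone and, on warming, dehydrogenates it through its only enol (toward C2) to the 4,4-dimethylcyclohexenone; the bridgehead C13 alcohol can be neither oxidised nor transposed and the C15 enone has no enolisable hydrogen.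

Step 22
Reactants: 32 ring A enone
Product: 33 C15 alcohol (hydroxyl syn to the C9–C11–C12 bridge, anti to O13), C6 still the dimethyl acetal
Conditions: Me4NBH(OAc)3, MeCN/AcOH, −30 → 0 °C
Reagents that add atoms: none
Why: Evans–Saksena reduction: the C13 hydroxyl exchanges onto boron and delivers hydride to C15 from the exo face, the face of O13 away from the three-carbon bridge, giving the 1,3-anti diol. Ketones without a neighbouring hydroxyl, such as the ring A enone, are not reduced by triacetoxyborohydride, which secures chemoselectivity.

Step 23
Reactants: 33 C15 alcohol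
Product: 34 target CNP0521079.1
Conditions: PPTS, acetone/H2O, 40 °C
Reagents that add atoms: water, O
Why: Mild acid-catalysed hydrolysis of the dimethyl acetal releases the C6 aldehyde last; a weak acid and short reaction time are chosen to avoid allylic transposition of the 15-ol and epimerisation at C5.

## Compound list

1 | 4,4-dimethylcyclohexanone | CC1(C)CCC(=O)CC1 | starting material
2 | methyl 5,5-dimethyl-2-oxocyclohexane-1-carboxylate | COC(=O)C1CC(C)(C)CCC1=O | intermediate
3 | methyl 5,5-dimethyl-2-oxo-1-(phenylselanyl)cyclohexane-1-carboxylate | COC(=O)C1([Se]c2ccccc2)CC(C)(C)CCC1=O | intermediate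
4 | methyl 5,5-dimethyl-2-oxo-1-(phenylseleninyl)cyclohexane-1-carboxylate | COC(=O)C1([Se](=O)c2ccccc2)CC(C)(C)CCC1=O | intermediate
5 | methyl 3,3-dimethyl-6-oxocyclohex-1-ene-1-carboxylate | COC(=O)C1=CC(C)(C)CCC1=O | intermediate
6 | methyl (6S)-6-ethenyl-5,5-dimethyl-2-oxocyclohexane-1-carboxylate | COC(=O)C1C(=O)CCC(C)(C)[C@H]1C=C | intermediate
7 | methyl (1S,6R)-6-ethenyl-1-(hydroxymethyl)-5,5-dimethyl-2-oxocyclohexane-1-carboxylate | OC[C@]1(C(=O)OC)C(=O)CCC(C)(C)[C@H]1C=C | intermediate
8 | methyl (1S,2S,6R)-6-ethenyl-2-hydroxy-1-(hydroxymethyl)-5,5-dimethylcyclohexane-1-carboxylate | OC[C@]1(C(=O)OC)[C@@H](O)CCC(C)(C)[C@H]1C=C | intermediate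
9 | bis(tert-butyldimethylsilyl) ether of 8 (O1 and O9) | CC(C)(C)[Si](C)(C)OC[C@]1(C(=O)OC)[C@@H](O[Si](C)(C)C(C)(C)C)CCC(C)(C)[C@H]1C=C | intermediate
10 | C6 aldehyde from ozonolysis of 9 | CC(C)(C)[Si](C)(C)OC[C@]1(C(=O)OC)[C@@H](O[Si](C)(C)C(C)(C)C)CCC(C)(C)[C@H]1C=O | intermediate
11 | C6 dimethyl acetal, C20 methyl ester, O1 and O9 silyl ethers | CC(C)(C)[Si](C)(C)OC[C@]1(C(=O)OC)[C@@H](O[Si](C)(C)C(C)(C)C)CCC(C)(C)[C@H]1C(OC)OC | intermediate
12 | C20 primary alcohol (C9 arm silylated) | CC(C)(C)[Si](C)(C)OC[C@]1(CO)[C@@H](O[Si](C)(C)C(C)(C)C)CCC(C)(C)[C@H]1C(OC)OC | intermediate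
13 | C20 acetoacetate ester | CC(C)(C)[Si](C)(C)OC[C@]1(COC(=O)CC(C)=O)[C@@H](O[Si](C)(C)C(C)(C)C)CCC(C)(C)[C@H]1C(OC)OC | intermediate
14 | C9 primary alcohol with C20 acetoacetate | OC[C@]1(COC(=O)CC(C)=O)[C@@H](O[Si](C)(C)C(C)(C)C)CCC(C)(C)[C@H]1C(OC)OC | intermediate
15 | C9 aldehyde with C20 acetoacetate | O=C[C@]1(COC(=O)CC(C)=O)[C@@H](O[Si](C)(C)C(C)(C)C)CCC(C)(C)[C@H]1C(OC)OC | intermediate
16 | spiro 3-acetyl-5,6-dihydro-2H-pyran-2-one carrying ring A (dienophile) | CC(=O)C1=C[C@]2(COC1=O)[C@@H](O[Si](C)(C)C(C)(C)C)CCC(C)(C)[C@H]2C(OC)OC | intermediate
17 | 3-chlorobutan-2-one | CC(Cl)C(C)=O | starting material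
18 | thiophenol | Sc1ccccc1 | starting material
19 | 3-(phenylthio)butan-2-one | CC(Sc1ccccc1)C(C)=O | intermediate
20 | 3-chloro-3-(phenylthio)butan-2-one | CC(Cl)(Sc1ccccc1)C(C)=O | intermediate
21 | 3-(phenylthio)but-3-en-2-one | C=C(Sc1ccccc1)C(C)=O | intermediate
22 | 2-acetoxy-3-(phenylthio)buta-1,3-diene | C=C(OC(C)=O)C(=C)Sc1ccccc1 | intermediate
23 | cycloadduct: lactone-fused cyclohexene with C8 acetyl, C13 enol acetate, C12 sulfide | CC(=O)[C@]23CC(OC(C)=O)=C(Sc4ccccc4)C[C@H]2[C@]1(COC3=O)[C@@H](O[Si](C)(C)C(C)(C)C)CCC(C)(C)[C@H]1C(OC)OC | intermediate
24 | C13 ketone with C12 phenylthio group | CC(=O)[C@]23CC(=O)C(Sc4ccccc4)C[C@H]2[C@]1(COC3=O)[C@@H](O[Si](C)(C)C(C)(C)C)CCC(C)(C)[C@H]1C(OC)OC | intermediate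
25 | C8 acetyl, C13 ketone (diketone) | CC(=O)[C@]23CC(=O)CC[C@H]2[C@]1(COC3=O)[C@@H](O[Si](C)(C)C(C)(C)C)CCC(C)(C)[C@H]1C(OC)OC | intermediate
26 | tetracyclic ketol (13-hydroxy, 15-oxo, C16 methylene) | C1C(=O)[C@]23C[C@@]1(O)CC[C@H]2[C@]1(COC3=O)[C@@H](O[Si](C)(C)C(C)(C)C)CCC(C)(C)[C@H]1C(OC)OC | intermediate
27 | Mannich base (16-(dimethylaminomethyl) ketone) | CN(C)CC1C(=O)[C@]23C[C@@]1(O)CC[C@H]2[C@]1(COC3=O)[C@@H](O[Si](C)(C)C(C)(C)C)CCC(C)(C)[C@H]1C(OC)OC | intermediate
28 | methiodide of 27 | C[N+](C)(C)CC1C(=O)[C@]23C[C@@]1(O)CC[C@H]2[C@]1(COC3=O)[C@@H](O[Si](C)(C)C(C)(C)C)CCC(C)(C)[C@H]1C(OC)OC.[I-] | intermediate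
29 | 16-methylene-15-ketone, 13-hydroxy, O1-TBS, C6 acetal | C=C1C(=O)[C@]23C[C@@]1(O)CC[C@H]2[C@]1(COC3=O)[C@@H](O[Si](C)(C)C(C)(C)C)CCC(C)(C)[C@H]1C(OC)OC | intermediate
30 | C1,C13 diol with 16-methylene-15-ketone | C=C1C(=O)[C@]23C[C@@]1(O)CC[C@H]2[C@]1(COC3=O)[C@@H](O)CCC(C)(C)[C@H]1C(OC)OC | intermediate
31 | C1 ketone (saturated ring A) with 16-methylene-15-ketone | C=C1C(=O)[C@]23C[C@@]1(O)CC[C@H]2[C@]1(COC3=O)C(=O)CCC(C)(C)[C@H]1C(OC)OC | intermediate
32 | ring A enone with 16-methylene-15-ketone, C6 acetal | C=C1C(=O)[C@]23C[C@@]1(O)CC[C@H]2[C@]1(COC3=O)C(=O)C=CC(C)(C)[C@H]1C(OC)OC | intermediate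
33 | 15-alcohol, ring A enone, C6 acetal | C=C1[C@@H](O)[C@]23C[C@@]1(O)CC[C@H]2[C@]1(COC3=O)C(=O)C=CC(C)(C)[C@H]1C(OC)OC | intermediate
34 | CNP0521079.1 | C=C1[C@@H](O)[C@]23C[C@@]1(O)CC[C@H]2[C@]1(COC3=O)C(=O)C=CC(C)(C)[C@H]1C=O | target

## Step count and least certain steps

Total: 23 steps. Longest linear sequence: 20 steps (steps 1–11 and 15–23); the diene takes 3 steps (12–14).

**Step 15 (key step).** The most likely failure is a slow cycloaddition at the neopentyl carbon C9. Lewis-acid ionisation of the dimethyl acetal, hetero-cycloaddition through the acetyl oxygen and decomposition of the diene could then compete. Facial discrimination between the C1 and C5 arms could also be incomplete, because the equatorial C1 silyloxy group lies gauche to the incoming terminus. The fallback sets out from 21 and 16 and returns at 24. The potassium enolate of 21 is silylated with Et3SiCl to give 2-(triethylsilyloxy)-3-(phenylthio)buta-1,3-diene F1, a more electron-rich partner that should add to 16 without Lewis acid (toluene, 80 °C, or high pressure), giving the triethylsilyl enol ether cycloadduct F2. Acetic-acid-buffered Bu4NF at 0 °C then cleaves the enol ether directly to 24, so step 16 is not needed.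

**Step 3.** Enantiofacial discrimination may be poor at a β-carbon next to the quaternary centre, or the chelating β-keto ester product may hold the rhodium and stop turnover. The fallback sets out from 5 and returns at 8.
- Copper-catalysed addition of CH2=CHMgBr (CuBr·SMe2, THF, −78 °C) gives racemic material, that is 6 together with its enantiomer ent-6 F3.
- The same hydroxymethylation and directed reduction give 7 and 8 together with their enantiomers ent-7 F4 and ent-8 F5.
- Acylation of the primary hydroxyl with (S)-O-methylmandelic acid (DCC, DMAP) gives the (S)-O-methylmandelate of 8 F6 and the diastereomeric (S)-O-methylmandelate of ent-8 F7, which are separated by chromatography or crystallisation.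
- Methanolysis of F6 (K2CO3, MeOH) returns 8.

**Step 18.** The aldol equilibrium may not favour the ketol (the bicyclo[3.2.1]octane is strained and the acetyl group must be axial), or the acetyl group may be lost by retro-Claisen cleavage. The fallback sets out from 25 and returns at 26. Soft enolisation with (c-C6H11)2BCl and Et3N in Et2O (−78 → 0 °C) takes the methyl ketone at its methyl group. The enol borinate adds to the C13 ketone to give the covalent dicyclohexylboron aldolate F8, which does not revert, and work-up with pH 7 buffer releases 26 without alkoxide base.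

**Step 22.** The tertiary bridgehead hydroxyl may exchange onto boron too slowly, leaving the ketone untouched or allowing slow undirected reduction. The fallback sets out from 29 and returns at 33; it reduces C15 while it is the only ketone.
- Luche reduction (NaBH4, CeCl3·7H2O, MeOH, −78 °C, hydride from the exo face) gives the 15-alcohol with O1-TBS F9.
- Ac2O, DMAP and pyridine give the 15-acetate F10.
- HF·pyridine gives the C1 alcohol 15-acetate F11.
- IBX in DMSO gives, through the C1 ketone 15-acetate F12, the ring A enone 15-acetate F13.
- K2CO3 in MeOH at 0 °C removes the acetate to give 33.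

## Further compounds

F1 | step 15 | 2-(triethylsilyloxy)-3-(phenylthio)buta-1,3-diene | C=C(O[Si](CC)(CC)CC)C(=C)Sc1ccccc1
F2 | step 15 | triethylsilyl enol ether cycloadduct (13-silyloxy analogue of 23) | CC(=O)[C@]23CC(O[Si](CC)(CC)CC)=C(Sc4ccccc4)C[C@H]2[C@]1(COC3=O)[C@@H](O[Si](C)(C)C(C)(C)C)CCC(C)(C)[C@H]1C(OC)OC
F3 | step 3 | ent-6, methyl (6R)-6-ethenyl-5,5-dimethyl-2-oxocyclohexane-1-carboxylate | COC(=O)C1C(=O)CCC(C)(C)[C@@H]1C=C
F4 | step 3 | ent-7, methyl (1R,6S)-6-ethenyl-1-(hydroxymethyl)-5,5-dimethyl-2-oxocyclohexane-1-carboxylate | OC[C@@]1(C(=O)OC)C(=O)CCC(C)(C)[C@@H]1C=C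
F5 | step 3 | ent-8, methyl (1R,2R,6S)-6-ethenyl-2-hydroxy-1-(hydroxymethyl)-5,5-dimethylcyclohexane-1-carboxylate | OC[C@@]1(C(=O)OC)[C@H](O)CCC(C)(C)[C@@H]1C=C
F6 | step 3 | (S)-O-methylmandelate of 8 (ester on O9) | CO[C@@H](c1ccccc1)C(=O)OC[C@]1(C(=O)OC)[C@@H](O)CCC(C)(C)[C@H]1C=C
F7 | step 3 | (S)-O-methylmandelate of ent-8 (ester on O9) | CO[C@@H](c1ccccc1)C(=O)OC[C@@]1(C(=O)OC)[C@H](O)CCC(C)(C)[C@@H]1C=C
F8 | step 18 | dicyclohexylboron aldolate of 26 (O13–B) | C1C(=O)[C@]23C[C@@]1(OB(C4CCCCC4)C4CCCCC4)CC[C@H]2[C@]1(COC3=O)[C@@H](O[Si](C)(C)C(C)(C)C)CCC(C)(C)[C@H]1C(OC)OC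
F9 | step 22 | 15-alcohol with O1-TBS, 16-methylene, C6 acetal | C=C1[C@@H](O)[C@]23C[C@@]1(O)CC[C@H]2[C@]1(COC3=O)[C@@H](O[Si](C)(C)C(C)(C)C)CCC(C)(C)[C@H]1C(OC)OC
F10 | step 22 | 15-acetate with O1-TBS | C=C1[C@@H](OC(C)=O)[C@]23C[C@@]1(O)CC[C@H]2[C@]1(COC3=O)[C@@H](O[Si](C)(C)C(C)(C)C)CCC(C)(C)[C@H]1C(OC)OC
F11 | step 22 | C1 alcohol 15-acetate | C=C1[C@@H](OC(C)=O)[C@]23C[C@@]1(O)CC[C@H]2[C@]1(COC3=O)[C@@H](O)CCC(C)(C)[C@H]1C(OC)OC
F12 | step 22 | C1 ketone 15-acetate (saturated ring A) | C=C1[C@@H](OC(C)=O)[C@]23C[C@@]1(O)CC[C@H]2[C@]1(COC3=O)C(=O)CCC(C)(C)[C@H]1C(OC)OC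
F13 | step 22 | ring A enone 15-acetate | C=C1[C@@H](OC(C)=O)[C@]23C[C@@]1(O)CC[C@H]2[C@]1(COC3=O)C(=O)C=CC(C)(C)[C@H]1C(OC)OC
A1 | alternative 1 | ring A enone bearing the tethered (Z)-2-acetoxyvinyl ester | CC1(OCCO1)CC[C@H](CC(=O)O/C=C\OC(C)=O)C2=CC(C)(C)CCC2=O
A2 | alternative 1 | cyclobutane-fused ring A and lactone | CC1(OCCO1)CC[C@@H]2CC(=O)O[C@H]3[C@@H](OC(C)=O)[C@@H]4C(C)(C)CCC(=O)[C@]234
A3 | alternative 2 | 6-alkenyl δ-lactone with α-propargyl group (C8 and C12 not specified) | O=C1OC(/C=C/[C@]2(CO[Si](C)(C)C(C)(C)C)C(=O)CCC(C)(C)[C@H]2C(OC)OC)C2(OCCO2)CC1CC#C[Si](C)(C)C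
A4 | alternative 2 | cyclohexene carboxylic acid with C8 and C9 set | OC(=O)[C@@]1(CC#C[Si](C)(C)C)CC2(OCCO2)C=C[C@H]1[C@]3(CO[Si](C)(C)C(C)(C)C)C(=O)CCC(C)(C)[C@H]3C(OC)OC
A5 | alternative 3 | C13 ketone with C8 propargylic silyl ether | C#C[C@@H](O[Si](C)(C)C(C)(C)C)[C@]23CC(=O)CC[C@H]2[C@]1(COC3=O)C(=O)CCC(C)(C)[C@H]1C(OC)OC
A6 | alternative 3 | protected tetracycle with C13 hydroxyl and 16-ene | C=C1[C@@H](O[Si](C)(C)C(C)(C)C)[C@]23C[C@@]1(O)CC[C@H]2[C@]1(COC3=O)C(=O)CCC(C)(C)[C@H]1C(OC)OC
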